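## Structural features

The target is a 3,3''-biflavanone: two 2-(4-methoxyphenyl)chroman-4-one units joined by a single bond between C3 and C3'' (flavanone numbering; doubly primed locants belong to the unit whose ring A carries the 7''-methoxy group). Ring A of the unprimed unit is a 5,7-dihydroxy phloroglucinol ring and ring A of the other unit differs only by the 7''-O-methyl group, so the molecule is C2-symmetric except for one methyl ether. The four stereocentres C2, C3, C3'' and C2'' are contiguous and all R. In each pyranone ring (ring C) the aryl group on C2 and the C3–C3'' bond are cis, and the two halves stand in the like relationship. C3 and C3'' are tertiary C–H centres α to the C4 and C4'' ketones and β to the ring oxygens. Enolisation would convert the cis arrangement into the presumably more stable trans one, and β-elimination of the phenoxide (flavanone–chalcone opening) would erase C2 as well, so base, Lewis acids and strong protic acids are dangerous once the ketones exist. The electron-rich rings A and the three phenols add sensitivity to electrophiles and oxidants and call for protecting groups that leave without acid or base. The real difficulty is therefore not the skeleton but four contiguous centres with a cis relation at two epimerisable positions, on both sides of a congested C3–C3'' bond, together with the differentiation of the two rings A. The key step exploits the fact that C4 and C4'' carry the only carbonyl oxygens and that each neighbours a C3 (C3'') hydrogen trans to the adjacent C2 (C2'') aryl group. This is the pattern left by syn addition of H–B across a C3=C4 double bond from the face away from the aryl group, so both oxygens and both C3 hydrogens can be introduced together on a 3,3''-bi(2H-chromene), and the carbonyl groups appear only afterwards.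

## Logic of the disconnections

17 to 16. The three O–CH2Ph bonds at O5, O7 and O5'' are cut; no skeletal bond is touched. The phenols must be masked through hydride, boronate and borane chemistry, and the mask must leave without acid or base because C3 and C3'' are epimerisable in 17 and 16. For that reason O5'' is carried as a benzyl ether and not as a chelated methyl ether, which would need a boron or aluminium halide at the very end. The gain is an end-game of one neutral operation. The demand is that hydrogenolysis spares the benzylic C2–O and C2''–O ring bonds and the ketones.

16 to 15. The C4=O and C4''=O groups are traced back to carbinols. As long as C4 is a carbinol the neighbouring C3–H is not acidic, so the labile cis centres become ordinary sp3 centres. The forward step needs a neutral oxidant that tolerates benzyl ethers and acts on two hindered benzylic alcohols.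

15 to 13. The C4–O and C3–H bonds of both rings (four bonds) are cut, restoring the C3=C4 and C3''=C4'' double bonds. The H/OH pattern with hydrogen anti to the aryl group is a hydroboration retron. Four of the six stereocentres of 15 disappear, only C2 and C2'' remain, and C3–C3'' becomes the central bond of a diene that condensation chemistry can supply. The forward step must put boron on C4 and attack the face opposite the aryl group in both rings.

13 to 10 and 11 (through 12). The C2–aryl and C2''–aryl bonds are cut. Each joins an allylic, oxygen-bearing carbon to an electron-rich arene, which corresponds to a cation at C2 stabilised by the ring oxygen and an aryl group delivered from boron. Both aryl rings and the last two stereocentres are removed, and 10 has no stereocentre that matters. The forward step needs catalyst control of the face at two acetal carbons with the same sense, and attack at C2 and not at C4.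

10 to 8 (through 9). The C2–OEt and C2–H bonds are returned to lactone carbonyl groups. The lactone is the robust carrier of this oxidation level and gives a bicoumarin that condensation can make. The forward reduction must stop at the lactol level at both sites.

8 to 4 and 7. The C3''=C4'' bond and the O1''–C2'' lactone bond are cut, a Perkin-type condensation retron. This separates the two rings A with their different oxygen substituents, so the differentiation of the halves is decided by the choice of aldehyde. The demand is that the two condensations be run one after the other.

4 to 2 and 3. The C3=C4 bond and the O1–C2 lactone bond are cut. The C3–C3'' bond of the target is thereby traced to the CH2–CH2 bond of 3 and is bought, not made. Only one CH2 group of 3 may condense at this stage.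

2 to 1, and 7 to 6 to 5. Only O–benzyl bonds and one O–methyl bond are changed on commercial aldehydes. The chelation-controlled demethylation that would otherwise fall on the last step is moved to 5, where nothing can epimerise. The demand is regioselective alkylation, with the hydrogen-bonded ortho hydroxyl as the unreactive one.

## Other disconnections considered

Alternative 1: The cut is at C4a–C5 and C4a''–C5'', with the aromatic character of both rings A given up. It leads back to the bis(2,3-dihydro-4H-pyran-4-one) A1, in which C8a and C8a'' each carry a CH2–C(OR)=CH–CO2Me chain (R = benzyl in one half, methyl in the other). In the forward step a mild base removes a proton from C8 and from C8''. Each extended enolate attacks its ester carbonyl through C4a in a six-membered Claisen-type closure, methoxide leaves, and tautomerisation gives the phenol, so the product is the 7-O-benzyl ether A2.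
- In favour: O5–H and O5''–H emerge free, the two rings A are told apart by enol ether groups fixed long before, and aromatisation drives the closure. Only one hydrogenolysis separates A2 from the target, with no oxidation after the key step. On the end-game (one step against two) and on the number of protecting groups this alternative is better than the chosen plan.
- Against: the base meets a substrate whose C3–H and C3''–H are already α to the C4 carbonyl groups. Deprotonation there (the kinetically favoured site of a vinylogous ester) and β-elimination of the ring oxygen compete with the wanted deprotonation at C8, so the cis configuration is exposed at the stage where the chosen plan still has carbinols. The key step creates no stereocentre, so all four must already be present in A1. Its own assembly (two cis-2,3-disubstituted dihydropyranones joined at C3, each with a sensitive β-alkoxy enoate arm) is expected to need more steps than the seven that lead to 13.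
- Comparison: on structure it handles the differentiation of the rings A more elegantly but leaves the stereochemical problem untouched. On mechanism the closure is sound but runs under enolising conditions. On step count it gains one step after the key step and probably loses several before it.

Alternative 2: The cut removes the C2–H, C3–H, C2''–H and C3''–H bonds and leads to the flat protected 3,3''-biflavone A3. In the forward step Ru(cod)(2-methylallyl)2 with a chiral N-heterocyclic carbene ligand under H2 adds hydrogen syn to each pyranone C2=C3 bond and gives A4, which is the same compound as 16.
- In favour: syn addition gives the 2,3-cis relation by mechanism. On this point the alternative is the equal of the chosen plan, where the same relation comes from anti-aryl hydroboration. All four stereocentres arise in one catalytic step from a precursor without stereocentres, the ketones are present from the start, and A3 is open to short flavone chemistry. On step economy and elegance this is the better plan on paper, by some two to three steps.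
- Against: each C=C bond is tetrasubstituted, part of a vinylogous ester, and flanked by an aryl group and by the other flavone unit. Hindered rotation about C3–C3'' may make A3 a set of slowly interconverting atropisomers that offer different faces. The relation between the halves depends on the catalyst overriding the first-formed half. Hydrogenation of this type tends to continue to the C4 carbinols, which would bring back an oxidation step. The ketone A4 is formed in a medium that contains the base used to generate the carbene, with its C3–H already epimerisable.
- Comparison: the chosen plan divides the control into catalyst control at C2 and C2'' (cationic sp2 carbons) and substrate relay to C3 and C3'', each with a close analogy, and reaches the identical compound with C3 fixed before any carbonyl exists. The alternative is shorter but rests on one hydrogenation far more demanding than the usual cases.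

Alternative 3: The cut is at O1–C8a and C4–C4a in both units, so that both rings A are detached as arynes. What remains is the cis-fused dilactone A5, whose four stereocentres are C2, C3, C3'' and C2'' of the target. In the forward step NaOMe opens one lactone and the freed alkoxide adds to the first CsF-generated 3,5-dialkoxyaryne. The aryl anion formed ortho to an alkoxy group acylates the other lactone carbonyl, which closes ring C and releases the second alkoxide. That alkoxide repeats the sequence with the second aryne and the methyl ester, and the product is A6.
- In favour: A5 has the relative configuration (cis ring fusion, both aryl groups exo) that oxidative β,β-coupling of the matching cinnamic acid delivers in one operation, so the four centres cost almost nothing. The regiochemistry of alkoxide addition to such an aryne fits the 5,7-pattern, and four bonds and two rings form in one flask. On brevity and convergence this alternative is clearly better than the chosen plan.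
- Against: the two alkoxides are equivalent by symmetry but the two arynes must differ, so the first aryne has to react exactly once. This is a statistical problem that also yields the two symmetric products, whereas the chosen plan differentiates the halves at the outset. Methoxide and fluoride act on β-alkoxido esters that can cleave by retro-aldol reaction at C2–C3, and on the finished cis-flavanone, which they can epimerise or open. The dimerisation gives racemic A5, so a resolution replaces asymmetric catalysis. A6 still holds the chelated 5''-O-methyl group, whose removal needs a Lewis acid next to the labile centres.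
- Comparison: on structure the core matches a cheap dimer better than anything in the chosen plan. On mechanism carbanion and alkoxide chemistry runs beside epimerisable centres, against neutral steps in the chosen plan. On steps it is shorter, but with a statistical key step and a resolution.

Key step: step 8

Remark on descriptors: 13 is (2S,2''S) although C2 and C2'' have the same spatial arrangement as the 2R and 2''R centres of 15, 16 and 17. The letter changes because the sp2 C3 outranks the aryl carbon in 13 only, so the label (2R,2''R) would describe the enantiomer of 13. For the same reason C3 and C3'' are S in 15 and R in 16 and 17 without any change in space.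

Remark on the design of 13: O5'' is benzylated, not methylated, so that no chelation-directed demethylation is needed after the ketones exist.

Assumption: the (2R,3R) hydroxy acid of step 7 is taken to deliver the aryl group to the face that gives 13; if the sense is the opposite, the (2S,3S) acid from D-tartaric acid is used and nothing else changes.

## Route

Step 1
Reactants: 1 2,4,6-trihydroxybenzaldehyde
Product: 2 4,6-bis(benzyloxy)-2-hydroxybenzaldehyde
Conditions: BnBr (2.05 equiv), K2CO3 (2.2 equiv), DMF, 0 °C → rt
Reagents that add atoms: benzyl bromide, BrCc1ccccc1
Why: Williamson etherification; the para hydroxyl (most acidic) and one ortho hydroxyl are alkylated, while the last ortho hydroxyl is held in a hydrogen bond to the formyl oxygen and is the least nucleophilic, so controlled stoichiometry should stop at the bis(benzyl) ether.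

Step 2
Reactants: 2 4,6-bis(benzyloxy)-2-hydroxybenzaldehyde; 3 succinic anhydride (4 equiv)
Product: 4 [5,7-bis(benzyloxy)-2-oxo-2H-chromen-3-yl]acetic acid
Conditions: disodium succinate (1.5 equiv), neat melt, 150 °C; then aq. HCl
Reagents that add atoms: none
Why: Perkin condensation: the phenol is acylated by the anhydride, the carboxylate base enolises the anhydride-activated CH2, and aldol addition to the formyl group with loss of water closes the coumarin and leaves the second CH2CO2H arm on C3. The excess of 3 takes up the water of condensation as succinic acid and is meant to suppress a second condensation of 4 with 2.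

Step 3
Reactants: 5 2-hydroxy-4,6-dimethoxybenzaldehyde
Product: 6 2,6-dihydroxy-4-methoxybenzaldehyde
Conditions: AlCl3 (3.5 equiv), CH2Cl2, 0 °C → reflux; then 1 M HCl
Reagents that add atoms: none
Why: Chelation-controlled aryl methyl ether cleavage: aluminium bridged between the formyl oxygen and the ortho methoxy oxygen activates that O–CH3 bond for attack by chloride, while the para methoxy group cannot chelate and should be kept.

Step 4
Reactants: 6 2,6-dihydroxy-4-methoxybenzaldehyde
Product: 7 2-(benzyloxy)-6-hydroxy-4-methoxybenzaldehyde
Conditions: BnBr (1.05 equiv), K2CO3 (1.1 equiv), acetone, reflux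
Reagents that add atoms: benzyl bromide, BrCc1ccccc1
Why: Williamson etherification; only one hydroxyl of 6 at a time can hydrogen-bond to the formyl oxygen, the free one is alkylated, and the remaining one is then chelated and unreactive, so mono-benzylation should be clean.

Step 5
Reactants: 4 [5,7-bis(benzyloxy)-2-oxo-2H-chromen-3-yl]acetic acid; 7 2-(benzyloxy)-6-hydroxy-4-methoxybenzaldehyde
Product: 8 5,5'',7-tris(benzyloxy)-7''-methoxy-3,3''-bicoumarin (3,3''-bi(2H-chromene)-2,2''-dione)
Conditions: Ac2O (4 equiv), Et3N (3 equiv), 110 °C
Reagents that add atoms: none
Why: Perkin–Oglialoro coumarin synthesis: the mixed anhydride of 4 acylates the phenol of 7, and the CH2 group, activated by the carbonyl and by the C3=C4 bond of the first coumarin, is enolised and condenses with the formyl group. Loss of water closes the second lactone and creates C3''=C4''; the C3–C3'' bond is the former CH2–CH2 bond of 3.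

Step 6
Reactants: 8 5,5'',7-tris(benzyloxy)-7''-methoxy-3,3''-bicoumarin
Product: 10 5,5'',7-tris(benzyloxy)-2,2''-diethoxy-7''-methoxy-3,3''-bi(2H-chromene) (mixture of acetal diastereomers), via bis(lactol) 9 (not isolated)
Conditions: i-Bu2AlH (2.4 equiv), CH2Cl2, −78 °C; aq. potassium sodium tartrate; crude 9, EtOH, pyridinium p-toluenesulfonate (cat.), 3 Å MS, rt
Reagents that add atoms: ethanol, CCO
Why: Partial reduction of a lactone with i-Bu2AlH at low temperature stops at the aluminium hemiacetal, which gives the 2H-chromen-2-ol on work-up. Acid-catalysed acetal exchange through the oxygen-stabilised cation fixes both lactol carbons as ethyl acetals; their configuration is of no consequence because both are ionised again in step 7.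

Step 7
Reactants: 10 5,5'',7-tris(benzyloxy)-2,2''-diethoxy-7''-methoxy-3,3''-bi(2H-chromene); 11 4-methoxyphenylboronic acid (3 equiv)
Product: 13 (2S,2''S)-5,5'',7-tris(benzyloxy)-7''-methoxy-2,2''-bis(4-methoxyphenyl)-3,3''-bi(2H-chromene), via diethyl (4-methoxyphenyl)boronate 12 (not isolated)
Conditions: 11, EtOH, PhMe, azeotropic removal of water and solvent; then 10, (2R,3R)-4-(dibenzylamino)-2,3-dihydroxy-4-oxobutanoic acid (20 mol%), Yb(OTf)3 (20 mol%), EtOAc, −20 → 4 °C, dark
Reagents that add atoms: none
Why: Enantioselective addition of an aryl boronate to chromene acetals under combined chiral Brønsted acid and Lewis acid catalysis: the hydroxy acid exchanges onto boron to give a chiral acyloxyboronate that, helped by Yb(OTf)3, ionises the acetal to a benzopyrylium–borate ion pair, and the aryl group migrates from boron to C2 inside that pair. Both acetal carbons react through planar cations, so each new centre is set by the catalyst whatever the acetal configuration was, and the unlike diastereomer, which carries most of the stereochemical error, is removed by chromatography.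

Step 8
Reactants: 13 (2S,2''S)-5,5'',7-tris(benzyloxy)-7''-methoxy-2,2''-bis(4-methoxyphenyl)-3,3''-bi(2H-chromene)
Product: 15 (2R,3S,4S,2''R,3''S,4''S)-5,5'',7-tris(benzyloxy)-7''-methoxy-2,2''-bis(4-methoxyphenyl)-3,3''-bichromane-4,4''-diol (2,3-cis-3,4-trans in both rings), via 4,4''-bis(borane) adduct 14 (not isolated)
Conditions: BH3·SMe2 (6 equiv), THF, 0 °C → rt; then 3 M NaOH, 30% H2O2, 0 °C → rt
Reagents that add atoms: hydrogen peroxide, OO
Why: Each trisubstituted C3=C4 bond takes up H–B by the concerted four-centre syn addition of hydroboration, boron bonding to C4 (the only CH terminus) and hydrogen to the fully substituted C3; alkaline H2O2 then exchanges boron for hydroxyl with retention through 1,2-migration of C4 from boron to oxygen. The closest known reaction types are the anti-selective hydroboration–oxidation of 2-aryl-2H-chromenes to 2,3-trans-flavan-3-ols and the hydroboration of 3-substituted 2H-chromenes to trans-chroman-4-ols with boron on C4. No ring is closed. C3 and C4 are created together: their mutual relation (H and OH cis, hence C3–C3'' bond and OH trans) follows from the syn addition, and their relation to C2 follows from attack on the face opposite the C2 aryl group, which sits pseudo-axial to escape allylic strain with the C3 substituent and so screens one face of the half-chair. C3'' and C4'' are controlled in the same way by the C2'' aryl group, and because C2 and C2'' have the same configuration in space the like (2R,3S,4S,2''R,3''S,4''S) diol should result. The step needs boron on C4 and not on C3, which the trisubstituted pattern secures although the peri 5- and 5''-benzyloxy groups crowd C4, and it needs anti attack at both rings, which the two aryl groups secure. It also needs the second ring to react with free BH3 and not with the B–H of the borane already bound at C4; the large excess of BH3·SMe2 and the twist about the C3–C3'' bond of the diene are meant to ensure this.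

Step 9
Reactants: 15 (2R,3S,4S,2''R,3''S,4''S)-5,5'',7-tris(benzyloxy)-7''-methoxy-2,2''-bis(4-methoxyphenyl)-3,3''-bichromane-4,4''-diol
Product: 16 (2R,3R,2''R,3''R)-5,5'',7-tris(benzyloxy)-7''-methoxy-2,2''-bis(4-methoxyphenyl)-3,3''-bichromane-4,4''-dione
Conditions: Dess–Martin periodinane (3 equiv), pyridine (6 equiv), CH2Cl2, 0 °C → rt
Reagents that add atoms: none
Why: Dess–Martin oxidation: ligand exchange at iodine and removal of the carbinol hydrogen by acetate convert each secondary benzylic alcohol into the ketone under buffered, near-neutral conditions. C3–H and C3''–H, now α to carbonyl groups, meet neither strong base nor strong acid, so the 2,3-cis arrangement should be kept.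

Step 10
Reactants: 16 (2R,3R,2''R,3''R)-5,5'',7-tris(benzyloxy)-7''-methoxy-2,2''-bis(4-methoxyphenyl)-3,3''-bichromane-4,4''-dione
Product: 17 (2R,3R,2''R,3''R)-5,5'',7-trihydroxy-7''-methoxy-2,2''-bis(4-methoxyphenyl)-3,3''-bichromane-4,4''-dione (target)
Conditions: H2 (1 atm), Pd/C (10%), EtOAc, rt
Reagents that add atoms: none
Why: Catalytic hydrogenolysis of three aryl benzyl ethers over palladium under neutral conditions; O-benzyl bonds should cleave faster than the ring C2–O bonds or the ketones, and no acid or base is present that could epimerise C3 and C3''.

## Compound list

1 | 2,4,6-trihydroxybenzaldehyde | O=Cc1c(O)cc(O)cc1O | starting material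
2 | 4,6-bis(benzyloxy)-2-hydroxybenzaldehyde | O=Cc1c(O)cc(OCc2ccccc2)cc1OCc1ccccc1 | intermediate
3 | succinic anhydride | O=C1CCC(=O)O1 | starting material
4 | [5,7-bis(benzyloxy)-2-oxo-2H-chromen-3-yl]acetic acid | OC(=O)CC1=Cc2c(OCc3ccccc3)cc(OCc3ccccc3)cc2OC1=O | intermediate
5 | 2-hydroxy-4,6-dimethoxybenzaldehyde | COc1cc(O)c(C=O)c(OC)c1 | starting material
6 | 2,6-dihydroxy-4-methoxybenzaldehyde | COc1cc(O)c(C=O)c(O)c1 | intermediate
7 | 2-(benzyloxy)-6-hydroxy-4-methoxybenzaldehyde | COc1cc(O)c(C=O)c(OCc2ccccc2)c1 | intermediate
8 | 5,5'',7-tris(benzyloxy)-7''-methoxy-3,3''-bicoumarin | O=C1Oc2cc(OCc3ccccc3)cc(OCc3ccccc3)c2C=C1C1=Cc2c(OCc3ccccc3)cc(OC)cc2OC1=O | intermediate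
9 | 5,5'',7-tris(benzyloxy)-7''-methoxy-3,3''-bi(2H-chromene)-2,2''-diol, bis(lactol), mixture of diastereomers | OC1Oc2cc(OCc3ccccc3)cc(OCc3ccccc3)c2C=C1C1=Cc2c(OCc3ccccc3)cc(OC)cc2OC1O | intermediate
10 | 5,5'',7-tris(benzyloxy)-2,2''-diethoxy-7''-methoxy-3,3''-bi(2H-chromene), mixture of acetal diastereomers | CCOC1Oc2cc(OCc3ccccc3)cc(OCc3ccccc3)c2C=C1C1=Cc2c(OCc3ccccc3)cc(OC)cc2OC1OCC | intermediate
11 | 4-methoxyphenylboronic acid | COc1ccc(cc1)B(O)O | starting material
12 | diethyl (4-methoxyphenyl)boronate | CCOB(OCC)c1ccc(OC)cc1 | intermediate
13 | (2S,2''S)-5,5'',7-tris(benzyloxy)-7''-methoxy-2,2''-bis(4-methoxyphenyl)-3,3''-bi(2H-chromene) | COc1ccc([C@@H]2Oc3cc(OCc4ccccc4)cc(OCc4ccccc4)c3C=C2C2=Cc3c(OCc4ccccc4)cc(OC)cc3O[C@H]2c2ccc(OC)cc2)cc1 | intermediate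
14 | 4,4''-bis(borane) adduct of 13, drawn with BH2 on C4 and C4'', boron and the C3 hydrogen cis, both anti to the C2 aryl group | COc1ccc([C@@H]2Oc3cc(OCc4ccccc4)cc(OCc4ccccc4)c3[C@@H](B)[C@@H]2[C@H]2[C@H](B)c3c(OCc4ccccc4)cc(OC)cc3O[C@H]2c2ccc(OC)cc2)cc1 | intermediate
15 | (2R,3S,4S,2''R,3''S,4''S)-5,5'',7-tris(benzyloxy)-7''-methoxy-2,2''-bis(4-methoxyphenyl)-3,3''-bichromane-4,4''-diol | COc1ccc([C@@H]2Oc3cc(OCc4ccccc4)cc(OCc4ccccc4)c3[C@@H](O)[C@@H]2[C@H]2[C@H](O)c3c(OCc4ccccc4)cc(OC)cc3O[C@H]2c2ccc(OC)cc2)cc1 | intermediate
16 | (2R,3R,2''R,3''R)-5,5'',7-tris(benzyloxy)-7''-methoxy-2,2''-bis(4-methoxyphenyl)-3,3''-bichromane-4,4''-dione | COc1ccc([C@@H]2Oc3cc(OCc4ccccc4)cc(OCc4ccccc4)c3C(=O)[C@@H]2[C@H]2C(=O)c3c(OCc4ccccc4)cc(OC)cc3O[C@H]2c2ccc(OC)cc2)cc1 | intermediate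
17 | (2R,3R,2''R,3''R)-5,5'',7-trihydroxy-7''-methoxy-2,2''-bis(4-methoxyphenyl)-3,3''-bichromane-4,4''-dione | COc1ccc([C@@H]2Oc3cc(O)cc(O)c3C(=O)[C@@H]2[C@H]2C(=O)c3c(O)cc(OC)cc3O[C@H]2c2ccc(OC)cc2)cc1 | target

## Step count and least certain steps

Total: 10 steps. Longest linear sequence: 8 steps (steps 1, 2, 5, 6, 7, 8, 9, 10 from 1; the branch from 5 through steps 3 and 4 is equally long).

Step 8 (key step). The most likely failure is poor facial selectivity at the second ring. Once one ring has reacted, the B–H of the borane on C4 can be delivered across to the remaining C3''=C4'' bond under the control of the tether and not of the C2'' aryl group. Incomplete reaction of the second, peri-crowded alkene is the other risk. Loss of regiocontrol is less likely, although the electron-rich ring A electronically favours hydride delivery to C4. The fallback replaces hydroboration by hydrogenation followed by benzylic C–H oxidation, and sets out from 13. Hydrogenation with [Ir(cod)(PCy3)(py)]PF6 under H2 in CH2Cl2, a homogeneous catalyst that leaves benzyl ethers and the C2–O bonds alone, should add H2 syn and anti to the aryl groups and give the 2,3-cis bis(flavan) (2R,3R,2''R,3''R)-5,5'',7-tris(benzyloxy)-7''-methoxy-2,2''-bis(4-methoxyphenyl)-3,3''-bichromane F1. DDQ in CH2Cl2/H2O then abstracts hydride from C4 and C4'', assisted by the 5,7-dialkoxy rings A, and water captures the cations to give the C4-epimeric bis(flavan-4-ol) mixture F2, whose C4 configuration is irrelevant. Dess–Martin oxidation as in step 9 brings the material back to the route at 16.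

Step 7. The most likely failure is insufficient catalyst control or a stalled second addition, because the cations are stabilised by two alkoxy groups and carry a C3 substituent, so they are weak and hindered electrophiles; aryl transfer to C4 is a further possibility. The product is also a 2-aryl-2H-chromene that can racemise by reversible ring opening under light or acid. The fallback gives up asymmetric catalysis for a racemic addition and a separation, and sets out from 10. Treating 10 with 12, Yb(OTf)3 and an achiral hydroxy acid (glycolic acid) should give 13 together with its (2R,2''R) enantiomer F3 and the unlike (2R*,2''S*) diastereomer F4. F4 is removed on silica, and 13 is separated from F3 by preparative chromatography on a chiral stationary phase (amylose tris(3,5-dimethylphenylcarbamate)), which brings the material back at 13.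

Step 2. The most likely failure is sluggish condensation of the electron-rich, chelated aldehyde at the temperature the Perkin reaction needs, with competing second condensation to the symmetric bicoumarin. The fallback is a Wittig olefination, and sets out from 2. With the stabilised ylide Ph3P=C(CO2Me)CH2CO2Me in toluene at reflux, 2 should give dimethyl 2-[4,6-bis(benzyloxy)-2-hydroxybenzylidene]succinate F5. On continued heating F5 equilibrates about the double bond and lactonises to methyl [5,7-bis(benzyloxy)-2-oxo-2H-chromen-3-yl]acetate F6. LiOH in THF/H2O followed by acidification, which recloses the coumarin ring, returns the route at 4.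

Step 10. The most likely failure is over-reduction, namely hydrogenolysis of the doubly benzylic C2–O and C2''–O ring bonds or reduction of the ketones before the last benzyl ether has gone. The fallback is a non-reductive debenzylation from 16 with BCl3 and pentamethylbenzene as cation scavenger in CH2Cl2 at −78 °C, quenched cold with MeOH, which comes back at 17. The low temperature and the short exposure are meant to keep the Lewis acid from epimerising C3 and C3''. This fallback makes no new compound (entry F0).

Step 1. The most likely failure is loss of regiocontrol, giving mono-, bis- and tris(benzyl) ethers and some C-benzylation of the phloroglucinol ring. The fallback sets out from 1. Exhaustive benzylation (BnBr in excess, K2CO3, DMF, 60 °C) gives 2,4,6-tris(benzyloxy)benzaldehyde F7. One ortho benzyl ether is then cleaved with MgBr2·OEt2 in toluene/Et2O through magnesium chelation to the formyl oxygen, which comes back at 2.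

## Further compounds

F1 | step 8 | (2R,3R,2''R,3''R)-5,5'',7-tris(benzyloxy)-7''-methoxy-2,2''-bis(4-methoxyphenyl)-3,3''-bichromane | COc1ccc([C@@H]2Oc3cc(OCc4ccccc4)cc(OCc4ccccc4)c3C[C@@H]2[C@H]2Cc3c(OCc4ccccc4)cc(OC)cc3O[C@H]2c2ccc(OC)cc2)cc1
F2 | step 8 | 5,5'',7-tris(benzyloxy)-7''-methoxy-2,2''-bis(4-methoxyphenyl)-3,3''-bichromane-4,4''-diol, configuration of F1 at C2, C3, C3'', C2'', mixture of epimers at C4 and C4'' | COc1ccc([C@@H]2Oc3cc(OCc4ccccc4)cc(OCc4ccccc4)c3C(O)[C@@H]2[C@H]2C(O)c3c(OCc4ccccc4)cc(OC)cc3O[C@H]2c2ccc(OC)cc2)cc1
F3 | step 7 | (2R,2''R)-5,5'',7-tris(benzyloxy)-7''-methoxy-2,2''-bis(4-methoxyphenyl)-3,3''-bi(2H-chromene), enantiomer of 13 | COc1ccc([C@H]2Oc3cc(OCc4ccccc4)cc(OCc4ccccc4)c3C=C2C2=Cc3c(OCc4ccccc4)cc(OC)cc3O[C@@H]2c2ccc(OC)cc2)cc1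
F4 | step 7 | (2R*,2''S*)-5,5'',7-tris(benzyloxy)-7''-methoxy-2,2''-bis(4-methoxyphenyl)-3,3''-bi(2H-chromene), racemic, (2R,2''S) enantiomer drawn | COc1ccc([C@H]2Oc3cc(OCc4ccccc4)cc(OCc4ccccc4)c3C=C2C2=Cc3c(OCc4ccccc4)cc(OC)cc3O[C@H]2c2ccc(OC)cc2)cc1
F5 | step 2 | dimethyl 2-[4,6-bis(benzyloxy)-2-hydroxybenzylidene]succinate, mixture of alkene isomers | COC(=O)CC(=Cc1c(O)cc(OCc2ccccc2)cc1OCc1ccccc1)C(=O)OC
F6 | step 2 | methyl [5,7-bis(benzyloxy)-2-oxo-2H-chromen-3-yl]acetate | COC(=O)CC1=Cc2c(OCc3ccccc3)cc(OCc3ccccc3)cc2OC1=O
F0 | step 10 | none | none
F7 | step 1 | 2,4,6-tris(benzyloxy)benzaldehyde | O=Cc1c(OCc2ccccc2)cc(OCc2ccccc2)cc1OCc1ccccc1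
A1 | alternative 1 | bis(2,3-dihydro-4H-pyran-4-one) with the target configuration at C2, C3, C3'', C2'', C8a bearing an (E)-2-(benzyloxy)-4-methoxy-4-oxobut-2-enyl chain and C8a'' an (E)-2,4-dimethoxy-4-oxobut-2-enyl chain | COc1ccc([C@@H]2OC(C/C(OCc3ccccc3)=C\C(=O)OC)=CC(=O)[C@@H]2[C@H]2C(=O)C=C(C/C(OC)=C\C(=O)OC)O[C@H]2c2ccc(OC)cc2)cc1
A2 | alternative 1 | 7-O-benzyl ether of the target | COc1ccc([C@@H]2Oc3cc(OCc4ccccc4)cc(O)c3C(=O)[C@@H]2[C@H]2C(=O)c3c(O)cc(OC)cc3O[C@H]2c2ccc(OC)cc2)cc1
A3 | alternative 2 | 5,5'',7-tris(benzyloxy)-7''-methoxy-2,2''-bis(4-methoxyphenyl)-3,3''-bi(4H-chromene)-4,4''-dione (protected 3,3''-biflavone) | COc1ccc(cc1)-c1oc2cc(OCc3ccccc3)cc(OCc3ccccc3)c2c(=O)c1-c1c(-c2ccc(OC)cc2)oc2cc(OC)cc(OCc3ccccc3)c2c1=O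
A4 | alternative 2 | 5,7,5''-tri-O-benzyl ether of the target, identical with 16 | COc1ccc([C@@H]2Oc3cc(OCc4ccccc4)cc(OCc4ccccc4)c3C(=O)[C@@H]2[C@H]2C(=O)c3c(OCc4ccccc4)cc(OC)cc3O[C@H]2c2ccc(OC)cc2)cc1
A5 | alternative 3 | cis-fused 4,8-bis(4-methoxyphenyl)-3,7-dioxabicyclo[3.3.0]octane-2,6-dione, both aryl groups exo, configuration of the target at the four centres | COc1ccc(cc1)[C@@H]1OC(=O)[C@@H]2[C@H]1C(=O)O[C@H]2c1ccc(OC)cc1
A6 | alternative 3 | 5,7-di-O-benzyl-5''-O-methyl ether of the target | COc1ccc([C@@H]2Oc3cc(OCc4ccccc4)cc(OCc4ccccc4)c3C(=O)[C@@H]2[C@H]2C(=O)c3c(OC)cc(OC)cc3O[C@H]2c2ccc(OC)cc2)cc1
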